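Read the crests first.

| flask | starting material | partner | protic impurity | temperature | remark | time |
|---|---|---|---|---|---|---|
| Tuesday's | 0.010 M | 7 mM | 6.7 mM | 75 °C | run made earlier |  |
| Thursday's | 0.010 M | 7 mM | 15 mM | 90 °C | run made earlier |  |
| Saturday's | 0.020 M | 7 mM | 10 mM | 75 °C | run made earlier |  |
| south-east | 0.010 M | 7.00 mM | 10.0 mM | 100 °C |  | 5.0 h |
| north-west | 0.010 M | 7.00 mM | 10.0 mM | 80 °C |  | 5.0 h |
| north | 0.010 M | 7.00 mM | 10.0 mM |  | at 80 °C until 1.5 h, from then on at 100 °C | 5.0 h |

| run | time / h | target / % | starting material / % |
|---|---|---|---|
| Tuesday's | 1.33 | 9.4 | 87.1 |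
| Tuesday's | 3.00 | 14.3 | 79.1 |
| Tuesday's | 6.00 | 17.0 | 71.9 |
| Tuesday's | 15.0 | 12.6 | 65.1 |
| Thursday's | 0.667 | 10.3 | 80.5 |
| Thursday's | 1.50 | 13.7 | 68.8 |
| Thursday's | 3.00 | 11.8 | 56.2 |
| Thursday's | 8.00 | 4.0 | 38.3 |
| Saturday's | 2.50 | 12.2 | 79.9 |
| Saturday's | 6.00 | 12.9 | 71.2 |
| Saturday's | 10.0 | 12.1 | 65.3 |
| Saturday's | 15.0 | 10.1 | 61.1 |

(scatter of a reading: 0.5 percentage points)

1. the best flask by amount of target, in percent of the starting material charged; "all alike" if 1.5 percentage points covers them all (south-east / north-west / north / all alike)
2. amount of target at the end, in percent of the starting material charged, south-east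
3. amount of target at the end, in percent of the starting material charged, north-west
4. amount of target at the end, in percent of the starting material charged, north

In every earlier run target climbs, tops out and falls, so you want to know where the stop at 5.0 h lies against that crest. Figures below are fractions of the charge.

The highest reading stands at 6.00 h on Tuesday at 75 °C, and again at 6.00 h on Saturday at that temperature with different charges. You may therefore treat this crest time (the usual time of maximum) as a matter of temperature, coarse as the sampling is. Thursday at 90 °C, with more protic impurity as well, has its highest reading at 1.50 h, so the crest time as read from these runs halves every 7.50 K; call this the crest interval.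

Now climb the ladder, fastest first. At 100 °C the crest comes at 0.595 h, before north's change at 1.5 h, so south-east should end far past its top. At 80 °C the crest comes at 3.78 h, before the stop, so north-west should end near its top. North changes while that crest lies ahead, then runs on the hot clock.

Count each flask's age in crest times: north-west 1.32, south-east 8.40, north 6.28. Thursday's fall from 13.7 % to 4.0 % gives a logarithmic loss of 0.284 per crest time past the top. Take the height as the mean of Tuesday's and Thursday's tops, 15.3 %, since 10.0 mM of protic impurity lies between their charges. You then reckon 14.0 % for north-west, 1.88 % for south-east and 3.43 % for north.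

The forecast names north-west, with 15.5 % there (range 13.5 % to 17.5 %), 5 % in south-east and 7.5 % in north, above your two hot figures, on the ground that target “then decays first-order, at a rate roughly proportional to impurity”.

The simulation gives north-west as best, with 15.1 % there, 2.33 % in south-east and 4.56 % in north, in your order and each above your figure.

    starting material + protic impurity → quenched substrate (k = 0.00550 M⁻¹ s⁻¹, Ea = 70.0 kJ mol⁻¹)
    starting material + partner ⇌ target (K = 61.0 M⁻¹, k = 0.0160 M⁻¹ s⁻¹, Ea = 59.0 kJ mol⁻¹, ΔH = −3.00 kJ mol⁻¹)
    starting material → side product (k = 1.80 × 10⁻⁶ s⁻¹, Ea = 120 kJ mol⁻¹)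
    partner → decomposed reagent (k = 2.10 × 10⁻⁴ s⁻¹, Ea = 106 kJ mol⁻¹)
    (constants at 100 °C)

Between north-west and south-east, the crest interval of 7.50 K brings the crest 6.35 times earlier, while the step from partner to decomposed reagent speeds up 6.9 times. Take that speeding-up away and the gap of 13 percentage points shrinks to 4.1 points, the larger of the two temperature effects tested, though not the whole gap.

In a repeat of north-west at 55 °C, the crest interval puts the crest at 38.1 h, beyond the stop, so that repeat should end on the climb. It gives 10.5 %, with 85.4 % of its starting material still there.

The runs were computed on assumed constants, and the scatter is random.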